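Doubling the charge from green to ochre multiplies the late X reading by 9.93, so X is no fixed share of the D charged. Ochre also starts with a lag, with X at 4.2% after 0.250 h and 33.2% after 0.667 h. The rate climbs as X appears, which reads as autocatalysis, with X among the concentrations in the rate. Ochre then stands still with D at 57.0%, which reads as L being lost with time.

| flask | D | L | remark | time |
|---|---|---|---|---|
| green | 0.30 M | 1 equiv | run made earlier |  |
| grey | 0.15 M | 1 equiv | run made earlier |  |
| ochre | 0.60 M | 1 equiv | run made earlier |  |
| north-west | 0.30 M (fed, over 6.00 h) | 1.00 equiv | all but D at the start; D goes in evenly over 6.00 h, the run ends at 6.0 h | 6.0 h |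
| north-east | 0.30 M | 1.00 equiv | everything together in a closed stirred flask, run for 6.0 h | 6.0 h |
| south-west | 0.30 M | 1.00 equiv | a single well-mixed tank run continuously and read at steady state, 30.0 h in it on average |  |
| south | 0.30 M | 1.00 equiv | one stirred flow tank at steady state, fed with the mixture as stated, mean residence time 6.0 h |  |

- green (time / h: X / %, D / %): 0.667: 0, 97.9; 1.33: 3.0, 95.7; 2.00: 4.2, 95.1; 2.50: 4.9, 95.4; 3.00: 4.6, 93.9; 4.00: 3.7, 93.4
- grey (time / h: X / %, D / %): 0.667: 1.2, 100.5; 1.33: 0.7, 99.2; 2.00: 0, 100.2; 2.50: 1.8, 99.6; 3.00: 0.4, 96.3; 4.00: 0.8, 100.7
- ochre (time / h: X / %, D / %): 0.250: 4.2, 95.0; 0.667: 33.2, 67.3; 1.33: 43.0, 56.5; 2.00: 45.7, 57.5; 3.00: 44.0, 55.5; 4.00: 45.0, 57.0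

(standard deviation of a reading: 1 percentage point)

- the stated concentrations are those of everything mixed, before any reaction; amounts are the same in each set-up
- the feed brings no volume worth counting
- the earlier runs were made in a closed, stirred flask

- the set-up with the highest amount of X at the outlet or at the end, in percent of the D put in ("none" if the first two lie within 2 percentage points) (north-west / north-east / south-west / south / none)
- amount of X at the outlet or at the end, in percent of the D put in, north-west
- amount of X at the outlet or at the end, in percent of the D put in, north-east
- amount of X at the outlet or at the end, in percent of the D put in, south-west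
- amount of X at the outlet or at the end, in percent of the D put in, south

The bench rule says that a stirred tank yields what the closed flask holds at the residence time, here green's late mean of 4.40%. The border shows in a ratio: south-west's 30.0 h against the 2.50 h at which green has levelled off is 12.0. This tank's mean stay is far longer than that levelling time, and fresh L keeps entering it in the presence of its X.

The reckoning here therefore takes X to grow exponentially, with an exponent that goes with charged D times charged L. For equal charges c, that exponent is (c/c*) × (c/c*). Green's exponent is then 4 times grey's, and grey's mean X reading is 0.817%: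

gain in X concentration, green over grey = 10.8

gain = (w + 1) × (w × w + 1), so w = 1.70

c* = grey's charge / sqrt(ln w) = 0.206 M

This c* is the ignition concentration, the equal charge at which the exponent is one. It is rough, since grey's readings lie close to their scatter. As a rough guess of this reckoning, not a derivation, D at south-west's outlet is set near c*, which lies below the charge, and the D lost is read as X. The reckoning thus gives south-west X of 31.4%, puts south somewhat lower at its ratio of 2.40, and puts north-east near green.

The forecast differs: 1%, 4.4%, 4% and 4.5% for north-west, north-east, south-west and south, best none, with the words “I expect yields like batch”.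

The flasks give 0.189%, 5.20%, 36.2% and 33.4% in that order, best south-west.

    D + L + X → 2 X (k = 0.0110 M⁻² s⁻¹)
    D + L → X (k = 1.90 × 10⁻⁵ M⁻¹ s⁻¹)
    L → G (k = 4.00 × 10⁻⁴ s⁻¹)

South-west's outlet holds D at 0.191 M, beside the c* of 0.206 M. On c*, north-east has an exponent of 2.12. The neighbour flask with 4.00 equiv of L has an exponent of 8.49, and it ends with X at 92.4%.

(The data stem from a simulated flask with made-up constants; the scatter is artificial.)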